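The rate constants stand for no real mixture, and the outcome is calculated.

J is the reagent that D and G share in this flask.

    Q ⇌ Z (K1 = 0.15, k1 = 2.75 /h)
    G + J ⇌ X (K2 = 1.5 /M, k2 = 0.0991 /M/h)
    D + J ⇌ Q (K3 = 0.23 /M, k3 = 0.146 /M/h)

D 0.80 M; J 2.00 equiv (in portions, 4); G 1.00 equiv; time 6.0 d; the portions of J follow each other after 2.0 h, the first at the start

1. why nothing more happens at 6.0 d, or that something still does (it is still moving / all of D has reacted / J has run out first / forward and back rates have come level)
2. conversion of D at 6.0 d
3. amount of Q at 6.0 d, in percent of the D charged
4. amount of Z at 6.0 d, in percent of the D charged

- the reaction counts as stopped when no species that holds the D changes by six tenths of a point or more over the second half of the time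
- run time (flask): 6.0 d

- The quantity to carry is the hold H of J on D: the ratio of bound D (Q and Z together) to free D if the whole J charge stood free. It is the balance constant of D with J, times one plus the balance constant of Q to Z, times the J charge, which makes 0.423. With f the share of the J charge still free, bound D over free D is H times f.
- G has a hold of its own, the balance constant of G with J times the J charge, 2.40, and bound G over free G is that times f.
- The ledger follows the J charge into free J, X, Q and Z. Each D or G taken up costs one J, and the charges stand at 2.00 equiv of J and 1.00 equiv of G.
- A first guess lets G take its whole charge and D none, so f is 50.0 %. The entries at that f return 64.0 %, and a second round returns 59.1 %. The ledger swings, so a straight line through the two misses gives f as 60.3 %.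
- This reckoning then books 29.6 % of the J charge to X, 8.84 % to Q and 1.33 % to Z, beside the free share, and the books close at 100 %.
- In shares of the D charge, this gives a conversion of 20.3 %, with Q at 17.7 % and Z at 2.65 %.
- The approach comes next. The last portion of J goes in at 6.00 h. The forward half-life of G with the whole J charge present, 4.37 h, is longer than that of D, 2.97 h. The run time of 6.0 d is long against that half-life of G, so this reckoning expects that forward and back rates have come level, which is thermodynamic control.
- The forecast says forward and back rates have come level, with conversion 20.3 %, Q 17.7 % and Z 2.65 %: “six days is ample and the portionwise addition of J no longer matters”.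
- The simulation gives forward and back rates have come level, with conversion 20.3 %, Q 17.7 % and Z 2.65 %.
- In this flask 60 % of the J charge stands free, and H times that share is 0.254, the ratio of bound D to free D. The neighbour flask, charged with 0.48 M of D at the same equivalents, has a weaker hold than this flask, 0.254, and G's hold there is 1.44. Its ledger returns 73.4 %, then 66.4 %, and the straight line gives f as 68.1 %, so conversion comes to 14.7 %. The neighbour flask ends with 68 % of its J free, conversion 14.7 %, Q 12.8 % and Z 1.92 %.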